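**Retrosynthetic overview**

1. Kazinol A is traced back to its tris-silyl ether and then to a (2S,3S)-3-formylflavan; the formyl group at C3 is a traceless activating group, removed by decarbonylation.
2. Ring C (the pyran: O1, C2, C3, C4, C4a, C8a) is closed last by making the C2–C3 bond in an amine-catalysed [1,5]-hydride transfer/cyclisation of an ortho-(benzyloxy)cinnamaldehyde, so the CH2 of a plain benzyl ether becomes the C2 stereocentre.
3. Enabling feature: C2 lies between O1 and ring B, whose C4' oxygen is para to C1', so the C2–H bonds are hydridic and the derived oxocarbenium ion is doubly stabilised; C4 is the fifth atom from C2 (C2, O1, C8a, C4a, C4).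
4. The cyclisation precursor comes from ring A (2,4-dihydroxybenzaldehyde) and the ring B benzyl alcohol by Mitsunobu etherification and a Wittig two-carbon extension.
5. Both prenyl groups of ring B are placed early by a double aromatic Claisen rearrangement of the bis(1,1-dimethylallyl) ether of 3,4-dihydroxybenzaldehyde; rings A and B are bought, ring C is the only ring formed.

Key step: step 9

Remark: flavan numbering is used throughout (O1, C2, C3, C4, C4a, C5 to C8, C8a; ring B C1' to C6'). The sense of induction in step 9 is assigned from the usual face-shielding model of diarylprolinol silyl ether enamines; if the sense proved opposite, the mirror-image catalyst would be used in the same route.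
Remark: the catalyst of step 9 is (R)-2-[diphenyl(trimethylsilyloxy)methyl]pyrrolidine, C[Si](C)(C)OC(c1ccccc1)(c1ccccc1)[C@H]1CCCN1; it is regenerated and not consumed.

**Route**

Step 1
Reactants: 1 2,4-dihydroxybenzaldehyde
Product: 2 2-hydroxy-4-(triisopropylsilyloxy)benzaldehyde
Conditions: TIPSCl (1.05 equiv), imidazole, CH2Cl2, 0 °C to rt
Reagents that add atoms: triisopropylsilyl chloride, CC(C)[Si](Cl)(C(C)C)C(C)C
Why: Selective O-silylation; the 2-hydroxyl is hydrogen-bonded to the formyl group and hindered, so the bulky silyl chloride should react at the 4-hydroxyl only.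

Step 2
Reactants: 3 3,4-dihydroxybenzaldehyde; 4 3-chloro-3-methylbut-1-yne
Product: 5 3,4-bis(2-methylbut-3-yn-2-yloxy)benzaldehyde
Conditions: 4 (3 equiv), CuCl2·2H2O (1 mol %), DBU, MeCN, 0 °C
Reagents that add atoms: none
Why: Copper-catalysed propargylic substitution of a tertiary propargyl chloride by phenoxide is the standard way to make hindered aryl 1,1-dimethylpropargyl ethers, and an excess of 4 should drive both hydroxyls to the ether.

Step 3
Reactants: 5 3,4-bis(2-methylbut-3-yn-2-yloxy)benzaldehyde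
Product: 6 3,4-bis(2-methylbut-3-en-2-yloxy)benzaldehyde
Conditions: H2 (1 atm), Pd/CaCO3 poisoned with Pb(OAc)2 (Lindlar catalyst), quinoline, EtOAc, rt
Reagents that add atoms: none
Why: Lindlar semihydrogenation should stop at the terminal alkenes and leave the aryl aldehyde untouched.

Step 4
Reactants: 6 3,4-bis(2-methylbut-3-en-2-yloxy)benzaldehyde
Product: 7 3,4-dihydroxy-2,5-bis(3-methylbut-2-enyl)benzaldehyde
Conditions: PhNEt2, 120 °C, argon
Reagents that add atoms: none
Why: Double aromatic Claisen rearrangement; each 1,1-dimethylallyl ether has only one free ortho carbon (C2 for the 3-O ether, C5 for the 4-O ether), so each [3,3] shift delivers a normal prenyl group there, and tautomerisation frees the catechol. The basic solvent suppresses acid-induced chroman formation.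

Step 5
Reactants: 7 3,4-dihydroxy-2,5-bis(3-methylbut-2-enyl)benzaldehyde
Product: 8 3,4-bis(tert-butyldimethylsilyloxy)-2,5-bis(3-methylbut-2-enyl)benzaldehyde
Conditions: TBSCl (2.5 equiv), imidazole, DMAP (cat.), DMF, rt
Reagents that add atoms: tert-butyldimethylsilyl chloride, CC(C)(C)[Si](C)(C)Cl
Why: Standard phenol silylation; silyl ethers keep ring B electron-rich for the later hydride transfer and can be removed at the end without acid.

Step 6
Reactants: 8 3,4-bis(tert-butyldimethylsilyloxy)-2,5-bis(3-methylbut-2-enyl)benzaldehyde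
Product: 9 [3,4-bis(tert-butyldimethylsilyloxy)-2,5-bis(3-methylbut-2-enyl)phenyl]methanol
Conditions: NaBH4, THF/MeOH, 0 °C
Reagents that add atoms: none
Why: Borohydride reduction of an aryl aldehyde is fast at 0 °C and should outrun any methoxide attack on the aryl silyl ethers.

Step 7
Reactants: 2 2-hydroxy-4-(triisopropylsilyloxy)benzaldehyde; 9 [3,4-bis(tert-butyldimethylsilyloxy)-2,5-bis(3-methylbut-2-enyl)phenyl]methanol
Product: 10 2-{[3,4-bis(tert-butyldimethylsilyloxy)-2,5-bis(3-methylbut-2-enyl)phenyl]methoxy}-4-(triisopropylsilyloxy)benzaldehyde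
Conditions: PPh3, DIAD, THF, 0 °C to rt
Reagents that add atoms: none
Why: Mitsunobu etherification of a primary benzylic alcohol with an acidic salicylaldehyde phenol; the neutral conditions spare the aryl silyl ethers that carbonate bases would cleave.

Step 8
Reactants: 10 2-{[3,4-bis(tert-butyldimethylsilyloxy)-2,5-bis(3-methylbut-2-enyl)phenyl]methoxy}-4-(triisopropylsilyloxy)benzaldehyde; 11 (triphenylphosphoranylidene)acetaldehyde
Product: 12 (E)-3-[2-{[3,4-bis(tert-butyldimethylsilyloxy)-2,5-bis(3-methylbut-2-enyl)phenyl]methoxy}-4-(triisopropylsilyloxy)phenyl]prop-2-enal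
Conditions: 11 (1.2 equiv), toluene, 90 °C
Reagents that add atoms: none
Why: Wittig olefination with a stabilised formylmethylene ylide should give the (E)-cinnamaldehyde; the ylide carbon becomes C3 of the target.

Step 9
Reactants: 12 (E)-3-[2-{[3,4-bis(tert-butyldimethylsilyloxy)-2,5-bis(3-methylbut-2-enyl)phenyl]methoxy}-4-(triisopropylsilyloxy)phenyl]prop-2-enal
Product: 16 (2S,3S)-2-[3,4-bis(tert-butyldimethylsilyloxy)-2,5-bis(3-methylbut-2-enyl)phenyl]-7-(triisopropylsilyloxy)-3,4-dihydro-2H-chromene-3-carbaldehyde, via iminium ion 13 (not isolated), via enamine oxocarbenium cation 14 (not isolated), via ring-closed iminium ion 15 (not isolated)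
Conditions: (R)-2-[diphenyl(trimethylsilyloxy)methyl]pyrrolidine (20 mol %), CF3CO2H (20 mol %), ClCH2CH2Cl, 25 to 40 °C
Reagents that add atoms: none
Why: Proposed new method: the amine condenses with enal 12 to iminium ion 13, whose β-carbon (C4) takes a hydride through a six-membered transition state from the O1–CH2 group five atoms away ([1,5]-hydride transfer), giving cation 14 with a C3 enamine and a C2 oxocarbenium ion, which collapses by Mannich-type C3-to-C2 bond formation to iminium ion 15 and is hydrolysed by the water released in the condensation. The closest known reaction types are the Lewis-acid-catalysed hydride-transfer/cyclisation of ortho-vinylaryl benzyl ethers to racemic 2-arylchromans and the secondary-amine-catalysed enantioselective [1,5]-hydride transfer/cyclisation of enals bearing tertiary amine or dialkyl ether donors; iminium activation with an aryl benzyl ether donor has not been shown, but the C2–H bond here should be at least as hydridic as in those donors because the cation is stabilised by O1 and by the para silyloxy group at C4'. Ring C closes in a 6-endo-trig mode at the oxocarbenium carbon, with the enamine double bond exocyclic. C3 is set by the catalyst, whose diphenyl(silyloxy)methyl group shields one face of the (E)-enamine, and C2 is set relative to C3 in a chair-like transition state with ring B pseudo-equatorial on the (E)-oxocarbenium ion, which should give the trans (2S,3S) isomer with the (R)-catalyst; C3 is erased later, so the C2 configuration is what counts. The step needs three selectivities: hydride abstraction from C2 only (secured by the 1,5-geometry and the double stabilisation of the cation, which no allylic CH2 of the prenyl groups can match), capture of the cation by the tethered enamine faster than by the 2'-prenyl double bond (secured by the far higher nucleophilicity and proximity of the enamine), and kinetic control, so the reaction is stopped at full conversion to avoid retro-Mannich equilibration.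

Step 10
Reactants: 16 (2S,3S)-2-[3,4-bis(tert-butyldimethylsilyloxy)-2,5-bis(3-methylbut-2-enyl)phenyl]-7-(triisopropylsilyloxy)-3,4-dihydro-2H-chromene-3-carbaldehyde
Product: 17 (2S)-2-[3,4-bis(tert-butyldimethylsilyloxy)-2,5-bis(3-methylbut-2-enyl)phenyl]-7-(triisopropylsilyloxy)-3,4-dihydro-2H-chromene
Conditions: RhCl(PPh3)3 (1.1 equiv), PhCN, 110 °C
Reagents that add atoms: none
Why: Tsuji–Wilkinson decarbonylation (formyl C–H oxidative addition, CO de-insertion, C–H reductive elimination) should turn C3 into a CH2 group; C2 is not involved and keeps its configuration, and trisubstituted alkenes and silyl ethers are inert to the complex in the absence of H2.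

Step 11
Reactants: 17 (2S)-2-[3,4-bis(tert-butyldimethylsilyloxy)-2,5-bis(3-methylbut-2-enyl)phenyl]-7-(triisopropylsilyloxy)-3,4-dihydro-2H-chromene
Product: 18 Kazinol A, 4-[(2S)-7-hydroxy-3,4-dihydro-2H-chromen-2-yl]-3,6-bis(3-methylbut-2-enyl)benzene-1,2-diol
Conditions: TBAF (3.3 equiv), AcOH (3.3 equiv), THF, 0 °C, argon
Reagents that add atoms: none
Why: Fluoride cleaves all three aryl silyl ethers in one operation; the acetic acid buffer should keep the catechol from oxidising, and the acid-free conditions spare the prenyl groups and the labile benzylic C2–O1 bond.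

**Compound list**

1 | 2,4-dihydroxybenzaldehyde | O=Cc1ccc(O)cc1O | starting material
2 | 2-hydroxy-4-(triisopropylsilyloxy)benzaldehyde | O=Cc1ccc(O[Si](C(C)C)(C(C)C)C(C)C)cc1O | intermediate
3 | 3,4-dihydroxybenzaldehyde | O=Cc1ccc(O)c(O)c1 | starting material
4 | 3-chloro-3-methylbut-1-yne | C#CC(C)(C)Cl | starting material
5 | 3,4-bis(2-methylbut-3-yn-2-yloxy)benzaldehyde | O=Cc1ccc(OC(C)(C)C#C)c(OC(C)(C)C#C)c1 | intermediate
6 | 3,4-bis(2-methylbut-3-en-2-yloxy)benzaldehyde | O=Cc1ccc(OC(C)(C)C=C)c(OC(C)(C)C=C)c1 | intermediate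
7 | 3,4-dihydroxy-2,5-bis(3-methylbut-2-enyl)benzaldehyde | O=Cc1cc(CC=C(C)C)c(O)c(O)c1CC=C(C)C | intermediate
8 | 3,4-bis(tert-butyldimethylsilyloxy)-2,5-bis(3-methylbut-2-enyl)benzaldehyde | O=Cc1cc(CC=C(C)C)c(O[Si](C)(C)C(C)(C)C)c(O[Si](C)(C)C(C)(C)C)c1CC=C(C)C | intermediate
9 | [3,4-bis(tert-butyldimethylsilyloxy)-2,5-bis(3-methylbut-2-enyl)phenyl]methanol | OCc1cc(CC=C(C)C)c(O[Si](C)(C)C(C)(C)C)c(O[Si](C)(C)C(C)(C)C)c1CC=C(C)C | intermediate
10 | 2-{[3,4-bis(tert-butyldimethylsilyloxy)-2,5-bis(3-methylbut-2-enyl)phenyl]methoxy}-4-(triisopropylsilyloxy)benzaldehyde | O=Cc1ccc(O[Si](C(C)C)(C(C)C)C(C)C)cc1OCc1cc(CC=C(C)C)c(O[Si](C)(C)C(C)(C)C)c(O[Si](C)(C)C(C)(C)C)c1CC=C(C)C | intermediate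
11 | (triphenylphosphoranylidene)acetaldehyde | O=CC=P(c1ccccc1)(c1ccccc1)c1ccccc1 | starting material
12 | (E)-3-[2-{[3,4-bis(tert-butyldimethylsilyloxy)-2,5-bis(3-methylbut-2-enyl)phenyl]methoxy}-4-(triisopropylsilyloxy)phenyl]prop-2-enal | O=C/C=C/c1ccc(O[Si](C(C)C)(C(C)C)C(C)C)cc1OCc1cc(CC=C(C)C)c(O[Si](C)(C)C(C)(C)C)c(O[Si](C)(C)C(C)(C)C)c1CC=C(C)C | intermediate
13 | iminium ion of enal 12 and the (R)-catalyst, (E)-alkene | C[Si](C)(C)OC(c1ccccc1)(c1ccccc1)[C@H]1CCC[N+]1=C/C=C/c1ccc(O[Si](C(C)C)(C(C)C)C(C)C)cc1OCc1cc(CC=C(C)C)c(O[Si](C)(C)C(C)(C)C)c(O[Si](C)(C)C(C)(C)C)c1CC=C(C)C | intermediate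
14 | cation after [1,5]-hydride transfer, holding the (E)-enamine at C3 and the oxocarbenium ion at C2 | C[Si](C)(C)OC(c1ccccc1)(c1ccccc1)[C@H]1CCCN1/C=C/Cc1ccc(O[Si](C(C)C)(C(C)C)C(C)C)cc1[O+]=Cc1cc(CC=C(C)C)c(O[Si](C)(C)C(C)(C)C)c(O[Si](C)(C)C(C)(C)C)c1CC=C(C)C | intermediate
15 | ring-closed (2S,3R) iminium ion of aldehyde 16 and the (R)-catalyst | C[Si](C)(C)OC(c1ccccc1)(c1ccccc1)[C@H]1CCC[N+]1=C[C@H]1Cc2ccc(O[Si](C(C)C)(C(C)C)C(C)C)cc2O[C@@H]1c1cc(CC=C(C)C)c(O[Si](C)(C)C(C)(C)C)c(O[Si](C)(C)C(C)(C)C)c1CC=C(C)C | intermediate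
16 | (2S,3S)-2-[3,4-bis(tert-butyldimethylsilyloxy)-2,5-bis(3-methylbut-2-enyl)phenyl]-7-(triisopropylsilyloxy)-3,4-dihydro-2H-chromene-3-carbaldehyde (2,3-trans) | O=C[C@H]1Cc2ccc(O[Si](C(C)C)(C(C)C)C(C)C)cc2O[C@@H]1c1cc(CC=C(C)C)c(O[Si](C)(C)C(C)(C)C)c(O[Si](C)(C)C(C)(C)C)c1CC=C(C)C | intermediate
17 | (2S)-2-[3,4-bis(tert-butyldimethylsilyloxy)-2,5-bis(3-methylbut-2-enyl)phenyl]-7-(triisopropylsilyloxy)-3,4-dihydro-2H-chromene | CC(C)=CCc1cc([C@@H]2CCc3ccc(O[Si](C(C)C)(C(C)C)C(C)C)cc3O2)c(CC=C(C)C)c(O[Si](C)(C)C(C)(C)C)c1O[Si](C)(C)C(C)(C)C | intermediate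
18 | Kazinol A, 4-[(2S)-7-hydroxy-3,4-dihydro-2H-chromen-2-yl]-3,6-bis(3-methylbut-2-enyl)benzene-1,2-diol | CC(C)=CCc1cc([C@@H]2CCc3ccc(O)cc3O2)c(CC=C(C)C)c(O)c1O | target

**Step count and risks**

Total step count: 11. Longest linear sequence: 10 steps (steps 2 to 11, from 3,4-dihydroxybenzaldehyde).

Steps most likely to fail:

1. Step 9 (proposed new method). The hydride transfer may be slow because O1 and the 7-silyloxy group both feed electron density into the iminium acceptor. The C2 cation may be captured by the neighbouring 2'-prenyl double bond in a cation–olefin cyclisation. Facial control at C2 may be poor, or eroded by reversible ring opening under the amine salt. Fallback, known chemistry only, setting out from 8 and coming back at 17: commercially available 4-iodobenzene-1,3-diol (Oc1ccc(I)c(O)c1) is silylated with TIPSCl and imidazole at the hydroxyl para to iodine to give 2-iodo-5-(triisopropylsilyloxy)phenol F1. Aldehyde 8 is treated with vinylmagnesium bromide (CH2=CHMgBr) in THF at −78 °C to give racemic 1-[3,4-bis(tert-butyldimethylsilyloxy)-2,5-bis(3-methylbut-2-enyl)phenyl]prop-2-en-1-ol F2. A Heck reaction of F2 with F1 (Pd(OAc)2, Bu4NCl, NaHCO3, DMF), in which β-hydride elimination toward the carbinol gives the enol and then the ketone, should give 1-[3,4-bis(tert-butyldimethylsilyloxy)-2,5-bis(3-methylbut-2-enyl)phenyl]-3-[2-hydroxy-4-(triisopropylsilyloxy)phenyl]propan-1-one F3. Corey–Bakshi–Shibata reduction with (S)-2-methyl-CBS-oxazaborolidine and BH3·SMe2 should give (1R)-1-[3,4-bis(tert-butyldimethylsilyloxy)-2,5-bis(3-methylbut-2-enyl)phenyl]-3-[2-hydroxy-4-(triisopropylsilyloxy)phenyl]propan-1-ol F4. Intramolecular Mitsunobu etherification (PPh3, DIAD, THF) with inversion then closes ring C at O1–C2 and gives the (2S)-flavan 17 directly, so steps 7 to 10 are bypassed.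

2. Step 10. The alkyl rhodium intermediate at C3 may undergo β-hydride elimination (chromene formation) or β-aryloxy elimination (opening of ring C) instead of C–H reductive elimination. Fallback setting out from 16 and coming back at 17: Pinnick oxidation (NaClO2, NaH2PO4, 2-methylbut-2-ene, t-BuOH/H2O) gives (2S,3S)-2-[3,4-bis(tert-butyldimethylsilyloxy)-2,5-bis(3-methylbut-2-enyl)phenyl]-7-(triisopropylsilyloxy)-3,4-dihydro-2H-chromene-3-carboxylic acid F5. Coupling with N-hydroxyphthalimide (N,N'-diisopropylcarbodiimide, DMAP) gives its 1,3-dioxoisoindolin-2-yl ester F6. Radical reductive decarboxylation of this redox-active ester (Ru(bpy)3Cl2 as catalyst, 1-benzyl-1,4-dihydronicotinamide, t-BuSH, visible light) replaces the carboxyl group by hydrogen and returns 17; the C3 radical is quenched by the thiol and C2 is not touched.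

3. Step 2. The second tertiary etherification next to the first may stall, and the free neighbouring hydroxyl of the mono-ether may add to the copper-activated alkyne, closing a benzodioxane ring. Fallback setting out from 3 and coming back at 6, so that 5 and step 3 are bypassed: 2-methylbut-3-en-2-ol is converted with n-BuLi and di-tert-butyl dicarbonate into tert-butyl 2-methylbut-3-en-2-yl carbonate F7. Tsuji–Trost O-allylation of 3 with F7 under zerovalent palladium catalysis (Pd(PPh3)4, THF, 0 °C) should attack the more substituted allyl terminus and give the bis(1,1-dimethylallyl) ether 6 without any alkyne intermediate.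

**Further compounds**

F1 | step 9 | 2-iodo-5-(triisopropylsilyloxy)phenol | Oc1cc(O[Si](C(C)C)(C(C)C)C(C)C)ccc1I
F2 | step 9 | 1-[3,4-bis(tert-butyldimethylsilyloxy)-2,5-bis(3-methylbut-2-enyl)phenyl]prop-2-en-1-ol (racemic) | C=CC(O)c1cc(CC=C(C)C)c(O[Si](C)(C)C(C)(C)C)c(O[Si](C)(C)C(C)(C)C)c1CC=C(C)C
F3 | step 9 | 1-[3,4-bis(tert-butyldimethylsilyloxy)-2,5-bis(3-methylbut-2-enyl)phenyl]-3-[2-hydroxy-4-(triisopropylsilyloxy)phenyl]propan-1-one | O=C(CCc1ccc(O[Si](C(C)C)(C(C)C)C(C)C)cc1O)c1cc(CC=C(C)C)c(O[Si](C)(C)C(C)(C)C)c(O[Si](C)(C)C(C)(C)C)c1CC=C(C)C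
F4 | step 9 | (1R)-1-[3,4-bis(tert-butyldimethylsilyloxy)-2,5-bis(3-methylbut-2-enyl)phenyl]-3-[2-hydroxy-4-(triisopropylsilyloxy)phenyl]propan-1-ol | O[C@H](CCc1ccc(O[Si](C(C)C)(C(C)C)C(C)C)cc1O)c1cc(CC=C(C)C)c(O[Si](C)(C)C(C)(C)C)c(O[Si](C)(C)C(C)(C)C)c1CC=C(C)C
F5 | step 10 | (2S,3S)-2-[3,4-bis(tert-butyldimethylsilyloxy)-2,5-bis(3-methylbut-2-enyl)phenyl]-7-(triisopropylsilyloxy)-3,4-dihydro-2H-chromene-3-carboxylic acid | OC(=O)[C@H]1Cc2ccc(O[Si](C(C)C)(C(C)C)C(C)C)cc2O[C@@H]1c1cc(CC=C(C)C)c(O[Si](C)(C)C(C)(C)C)c(O[Si](C)(C)C(C)(C)C)c1CC=C(C)C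
F6 | step 10 | 1,3-dioxoisoindolin-2-yl (2S,3S)-2-[3,4-bis(tert-butyldimethylsilyloxy)-2,5-bis(3-methylbut-2-enyl)phenyl]-7-(triisopropylsilyloxy)-3,4-dihydro-2H-chromene-3-carboxylate | O=C(ON1C(=O)c2ccccc2C1=O)[C@H]1Cc2ccc(O[Si](C(C)C)(C(C)C)C(C)C)cc2O[C@@H]1c1cc(CC=C(C)C)c(O[Si](C)(C)C(C)(C)C)c(O[Si](C)(C)C(C)(C)C)c1CC=C(C)C
F7 | step 2 | tert-butyl 2-methylbut-3-en-2-yl carbonate | CC(C)(C)OC(=O)OC(C)(C)C=C
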